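Assumption: (−)-drimenol and buta-2,3-dien-1-ol are bought; positions follow drimane/labdane numbering (C17 = methyl on C8), with α the face of H-5 and H-9 and β the face of the C10 methyl.

**Retrosynthetic overview**
- The 14,15-diol is unmasked from a cyclic carbonate. The carbonate, the C12–C13 bond and the C14 stereocentre come from one new palladium-catalysed, ligand-controlled coupling of an (E)-alkenyl iodide, buta-2,3-dien-1-ol and CO2.
- The (E)-alkenyl iodide comes from the C11 aldehyde (Takai), which is the CH2OH carbon of drimenol.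
- The ring B triol comes from the drimenol C7=C8 alkene: α-face dihydroxylation (sets 8α-OH), oxidation at C7, then α-face hydroboration of the C6=C7 silyl enol ether (sets 6α-OH and 7β-O).
- No carbocycle is built: rings A and B with C5, C9 and C10 come intact from (−)-drimenol; the only ring formed is the temporary 1,3-dioxolan-2-one.

**Route**

Step 1
Reactants: 1 (−)-drimenol, (5S,9S,10S)-drim-7-en-11-ol
Product: 3 11-benzyloxydrim-7-ene, via sodium drim-7-en-11-olate 2 (not isolated)
Conditions: NaH, THF/DMF, 0 °C; then BnBr, n-Bu4NI (cat.), rt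
Reagents that add atoms: benzyl bromide, BrCc1ccccc1
Why: Williamson ether synthesis on the primary alkoxide touches no stereocentre and gives a group that survives until the alkene-free stage where it can be hydrogenolysed.

Step 2
Reactants: 3 11-benzyloxydrim-7-ene
Product: 4 11-benzyloxydrimane-7α,8α-diol
Conditions: OsO4 (5 mol %), NMO, acetone/H2O, rt
Reagents that add atoms: osmium tetroxide, O=[Os](=O)(=O)=O; N-methylmorpholine N-oxide, C[N+]1([O-])CCOCC1; water, O
Why: Upjohn syn-dihydroxylation occurs on the α face, opposite the axial C10 methyl and the β substituent on C9, which sets 8α-OH/8β-CH3 and a 7α-OH that is erased in step 3.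

Step 3
Reactants: 4 11-benzyloxydrimane-7α,8α-diol
Product: 5 11-benzyloxy-8α-hydroxydriman-7-one
Conditions: IBX, DMSO, rt
Reagents that add atoms: none
Why: IBX oxidation converts the secondary axial C7 alcohol to the ketone without cleaving the 1,2-diol, and the tertiary C8 alcohol cannot be oxidised.

Step 4
Reactants: 5 11-benzyloxy-8α-hydroxydriman-7-one
Product: 7 11-benzyloxy-7,8α-bis(triethylsilyloxy)drim-6-ene, via 8-O-triethylsilyl ketone 6 (not isolated)
Conditions: TESOTf (3 equiv), Et3N, CH2Cl2, 0 °C → rt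
Reagents that add atoms: triethylsilyl trifluoromethanesulfonate, CC[Si](CC)(CC)OS(=O)(=O)C(F)(F)F
Why: Silyl triflate/amine silylation protects the tertiary alcohol and forms the silyl enol ether, which can only form toward C6 because C8 is fully substituted.

Step 5
Reactants: 7 11-benzyloxy-7,8α-bis(triethylsilyloxy)drim-6-ene
Product: 9 11-benzyloxy-7β,8α-bis(triethylsilyloxy)driman-6α-ol, via 6α-alkylborane 8 (not isolated)
Conditions: BH3·THF, THF, 0 °C → rt; then NaOH, H2O2, 0 °C → rt
Reagents that add atoms: hydrogen peroxide, OO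
Why: Hydroboration–oxidation of a silyl enol ether puts boron β to oxygen and adds H–B syn on the α face (the β face is blocked by the axial methyls on C4, C8 and C10), so H-7 and boron are α, the 7-silyloxy group becomes β, and oxidation with retention gives the 6α alcohol.

Step 6
Reactants: 9 11-benzyloxy-7β,8α-bis(triethylsilyloxy)driman-6α-ol
Product: 10 11-benzyloxy-6α,7β,8α-tris(triethylsilyloxy)drimane
Conditions: TESOTf, 2,6-lutidine, CH2Cl2, −78 → 0 °C
Reagents that add atoms: triethylsilyl trifluoromethanesulfonate, CC[Si](CC)(CC)OS(=O)(=O)C(F)(F)F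
Why: Silyl triflate protection of the hindered equatorial alcohol makes the three ring hydroxyls uniform for one late desilylation and changes no stereocentre.

Step 7
Reactants: 10 11-benzyloxy-6α,7β,8α-tris(triethylsilyloxy)drimane
Product: 11 6α,7β,8α-tris(triethylsilyloxy)driman-11-ol
Conditions: H2 (1 atm), Pd/C (10 wt % Pd on carbon), EtOAc, rt
Reagents that add atoms: none
Why: Hydrogenolysis of the benzyl ether is clean because the molecule has no alkene at this stage and triethylsilyl ethers are stable in neutral ethyl acetate.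

Step 8
Reactants: 11 6α,7β,8α-tris(triethylsilyloxy)driman-11-ol
Product: 12 6α,7β,8α-tris(triethylsilyloxy)driman-11-al
Conditions: IBX, DMSO/THF, rt
Reagents that add atoms: none
Why: Neutral IBX oxidation of the primary alcohol stops at the aldehyde, and the equatorial β formyl group on C9 is the thermodynamic epimer, so C9 is not at risk.

Step 9
Reactants: 12 6α,7β,8α-tris(triethylsilyloxy)driman-11-al
Product: 13 (11E)-12-iodo-6α,7β,8α-tris(triethylsilyloxy)-13,14,15,16-tetranorlabd-11-ene
Conditions: CrCl2 (8 equiv), CHI3 (3 equiv), THF/1,4-dioxane, 0 °C → rt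
Reagents that add atoms: iodoform, IC(I)I
Why: Takai olefination is aldehyde-selective and non-basic, and elimination from the less crowded geminal dichromium adduct gives the E-iodoalkene, which fixes the C11=C12 geometry.

Step 10
Reactants: 13 (11E)-12-iodo-6α,7β,8α-tris(triethylsilyloxy)-13,14,15,16-tetranorlabd-11-ene; 14 buta-2,3-dien-1-ol
Product: 15 (11E,14R)-6α,7β,8α-tris(triethylsilyloxy)labda-11,13(16)-diene-14,15-diyl carbonate (cyclic 1,3-dioxolan-2-one)
Conditions: Pd2(dba)3·CHCl3 (2.5 mol %), DACH-phenyl Trost ligand (7.5 mol %; enantiomer chosen for the 14R configuration), K2CO3 (3 equiv), 14 (3 equiv), CO2 (1 atm), DMF, 40 °C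
Reagents that add atoms: carbon dioxide, O=C=O
Why: Proposed new method: oxidative addition of 13 to the zerovalent palladium–ligand complex, syn-carbopalladation of the allene at its central carbon (forming C12–C13 with retention of the E-alkene) and CO2 capture by the pendant alkoxide give a π-allylpalladium carbonate whose two faces interconvert by η3–η1–η3 slippage through the unsubstituted CH2 terminus, so the chiral ligand and not the remote decalin decides which complex undergoes 5-exo C–O closure at C14 and sets 14R; the closest known reactions are the racemic palladium-catalysed three-component coupling of 2,3-allenols, organic halides and CO2 to cyclic carbonates and the Trost-ligand-controlled dynamic kinetic asymmetric carbonate formation from vinyl epoxides through the same type of π-allyl intermediate, which have not been merged into a ligand-controlled alkenylative carboxylation.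

Step 11
Reactants: 15 (11E,14R)-6α,7β,8α-tris(triethylsilyloxy)labda-11,13(16)-diene-14,15-diyl carbonate
Product: 16 (11E,14R)-6α,7β,8α-trihydroxylabda-11,13(16)-diene-14,15-diyl carbonate
Conditions: HF·pyridine, pyridine, THF, 0 °C → rt
Reagents that add atoms: none
Why: Fluoride-driven desilylation (strong Si–F bond) removes all three triethylsilyl groups in a buffered medium that leaves the cyclic carbonate, the diene and every stereocentre untouched.

Step 12
Reactants: 16 (11E,14R)-6α,7β,8α-trihydroxylabda-11,13(16)-diene-14,15-diyl carbonate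
Product: 17 (11E,14R)-labda-11,13(16)-diene-6α,7β,8α,14,15-pentol (CNP0256357.2)
Conditions: K2CO3 (0.2 equiv), MeOH, 0 °C → rt
Reagents that add atoms: none
Why: Base-catalysed transesterification of the cyclic carbonate with methanol cleaves only acyl C–O bonds, so the C14–O bond and the 14R configuration are retained.

**Compound list**

1 | (−)-drimenol, (5S,9S,10S)-drim-7-en-11-ol | OC[C@H]1C(C)=CC[C@H]2C(C)(C)CCC[C@@]21C | starting material
2 | sodium drim-7-en-11-olate | [Na+].[O-]C[C@H]1C(C)=CC[C@H]2C(C)(C)CCC[C@@]21C | intermediate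
3 | 11-benzyloxydrim-7-ene | c3ccccc3COC[C@H]1C(C)=CC[C@H]2C(C)(C)CCC[C@@]21C | intermediate
4 | 11-benzyloxydrimane-7α,8α-diol | c3ccccc3COC[C@H]1[C@](C)(O)[C@H](O)C[C@H]2C(C)(C)CCC[C@@]21C | intermediate
5 | 11-benzyloxy-8α-hydroxydriman-7-one | c3ccccc3COC[C@H]1[C@](C)(O)C(=O)C[C@H]2C(C)(C)CCC[C@@]21C | intermediate
6 | 11-benzyloxy-8α-(triethylsilyloxy)driman-7-one | c3ccccc3COC[C@H]1[C@](C)(O[Si](CC)(CC)CC)C(=O)C[C@H]2C(C)(C)CCC[C@@]21C | intermediate
7 | 11-benzyloxy-7,8α-bis(triethylsilyloxy)drim-6-ene | c3ccccc3COC[C@H]1[C@](C)(O[Si](CC)(CC)CC)C(O[Si](CC)(CC)CC)=C[C@H]2C(C)(C)CCC[C@@]21C | intermediate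
8 | [11-benzyloxy-7β,8α-bis(triethylsilyloxy)driman-6α-yl]borane | c3ccccc3COC[C@H]1[C@](C)(O[Si](CC)(CC)CC)[C@@H](O[Si](CC)(CC)CC)[C@H](B)[C@H]2C(C)(C)CCC[C@@]21C | intermediate
9 | 11-benzyloxy-7β,8α-bis(triethylsilyloxy)driman-6α-ol | c3ccccc3COC[C@H]1[C@](C)(O[Si](CC)(CC)CC)[C@@H](O[Si](CC)(CC)CC)[C@H](O)[C@H]2C(C)(C)CCC[C@@]21C | intermediate
10 | 11-benzyloxy-6α,7β,8α-tris(triethylsilyloxy)drimane | c3ccccc3COC[C@H]1[C@](C)(O[Si](CC)(CC)CC)[C@@H](O[Si](CC)(CC)CC)[C@H](O[Si](CC)(CC)CC)[C@H]2C(C)(C)CCC[C@@]21C | intermediate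
11 | 6α,7β,8α-tris(triethylsilyloxy)driman-11-ol | OC[C@H]1[C@](C)(O[Si](CC)(CC)CC)[C@@H](O[Si](CC)(CC)CC)[C@H](O[Si](CC)(CC)CC)[C@H]2C(C)(C)CCC[C@@]21C | intermediate
12 | 6α,7β,8α-tris(triethylsilyloxy)driman-11-al | O=C[C@H]1[C@](C)(O[Si](CC)(CC)CC)[C@@H](O[Si](CC)(CC)CC)[C@H](O[Si](CC)(CC)CC)[C@H]2C(C)(C)CCC[C@@]21C | intermediate
13 | (11E)-12-iodo-6α,7β,8α-tris(triethylsilyloxy)-13,14,15,16-tetranorlabd-11-ene | I/C=C/[C@H]1[C@](C)(O[Si](CC)(CC)CC)[C@@H](O[Si](CC)(CC)CC)[C@H](O[Si](CC)(CC)CC)[C@H]2C(C)(C)CCC[C@@]21C | intermediate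
14 | buta-2,3-dien-1-ol | OCC=C=C | starting material
15 | (11E,14R)-6α,7β,8α-tris(triethylsilyloxy)labda-11,13(16)-diene-14,15-diyl carbonate | C=C(/C=C/[C@H]1[C@](C)(O[Si](CC)(CC)CC)[C@@H](O[Si](CC)(CC)CC)[C@H](O[Si](CC)(CC)CC)[C@H]2C(C)(C)CCC[C@@]21C)[C@@H]3COC(=O)O3 | intermediate
16 | (11E,14R)-6α,7β,8α-trihydroxylabda-11,13(16)-diene-14,15-diyl carbonate | C=C(/C=C/[C@H]1[C@](C)(O)[C@@H](O)[C@H](O)[C@H]2C(C)(C)CCC[C@@]21C)[C@@H]3COC(=O)O3 | intermediate
17 | (11E,14R)-labda-11,13(16)-diene-6α,7β,8α,14,15-pentol | C=C(/C=C/[C@H]1[C@](C)(O)[C@@H](O)[C@H](O)[C@H]2C(C)(C)CCC[C@@]21C)[C@@H](O)CO | target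

**Step count and risks**

Total step count: 12. Longest linear sequence: 12 steps (1 → 17); 14 is bought.

The three steps most likely to fail:

Step 10 (the new step). The risks are slow turnover with the hindered alkenyl iodide, epoxide or dihydrofuran by-products, and weak control at C14. The sense of induction cannot be predicted with confidence, so the ligand enantiomer is not assigned in advance. The fallback uses known chemistry and takes C14 from the chiral pool; it sets out from 13 and comes back to the route at 17. Commercial (S)-2,2-dimethyl-1,3-dioxolane-4-carbaldehyde F1 is homologated with dimethyl (1-diazo-2-oxopropyl)phosphonate (K2CO3, MeOH) to (R)-4-ethynyl-2,2-dimethyl-1,3-dioxolane F2. Copper-catalysed α-selective protoboration [(SIMes)CuCl, NaOt-Bu, B2pin2, MeOH, THF; SIMes = 1,3-dimesitylimidazolidin-2-ylidene] gives (R)-2,2-dimethyl-4-[1-(4,4,5,5-tetramethyl-1,3,2-dioxaborolan-2-yl)ethenyl]-1,3-dioxolane F3. Suzuki–Miyaura coupling of F3 with 13 [Pd(dppf)Cl2, K3PO4, THF/H2O, 50 °C] gives, with retention of the alkene geometry, (11E,14R)-14,15-O-isopropylidene-6α,7β,8α-tris(triethylsilyloxy)labda-11,13(16)-diene-14,15-diol F4. Camphorsulfonic acid in MeOH (0 °C → rt) then removes the three silyl ethers and the acetonide to give 17.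

Step 5. The risks are sluggish or unselective hydroboration of the crowded enol ether and β-elimination of the β-silyloxy borane. The fallback replaces hydroboration by oxidation and reduction; it sets out from 7 and comes back at 10. Rubottom oxidation (mCPBA, NaHCO3, CH2Cl2, 0 °C; α-face epoxidation followed by silyl transfer) gives 11-benzyloxy-6α,8α-bis(triethylsilyloxy)driman-7-one F5. NaBH4 (MeOH/THF, 0 °C; axial hydride delivery from the α face) gives 11-benzyloxy-6α,8α-bis(triethylsilyloxy)driman-7β-ol F6. TESOTf/2,6-lutidine then gives 10.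

Step 9. The risk is a slow Takai reaction of an aldehyde flanked by two fully substituted carbons, with incomplete E-selectivity. The fallback goes through an alkyne; it sets out from 12 and comes back at 13. Ohira–Bestmann homologation [dimethyl (1-diazo-2-oxopropyl)phosphonate, K2CO3, MeOH] gives 6α,7β,8α-tris(triethylsilyloxy)-13,14,15,16-tetranorlabd-11-yne F7. Syn, anti-Markovnikov hydrozirconation with Cp2Zr(H)Cl (THF, rt) gives the (E)-alkenylzirconocene chloride F8, which is treated in the same flask with I2 to give 13 with retention.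

**Further compounds**

F1 | step 10 | (S)-2,2-dimethyl-1,3-dioxolane-4-carbaldehyde | O=C[C@@H]1COC(C)(C)O1
F2 | step 10 | (R)-4-ethynyl-2,2-dimethyl-1,3-dioxolane | C#C[C@@H]1COC(C)(C)O1
F3 | step 10 | (R)-2,2-dimethyl-4-[1-(4,4,5,5-tetramethyl-1,3,2-dioxaborolan-2-yl)ethenyl]-1,3-dioxolane | C=C(B1OC(C)(C)C(C)(C)O1)[C@@H]2COC(C)(C)O2
F4 | step 10 | (11E,14R)-14,15-O-isopropylidene-6α,7β,8α-tris(triethylsilyloxy)labda-11,13(16)-diene-14,15-diol | C=C(/C=C/[C@H]1[C@](C)(O[Si](CC)(CC)CC)[C@@H](O[Si](CC)(CC)CC)[C@H](O[Si](CC)(CC)CC)[C@H]2C(C)(C)CCC[C@@]21C)[C@@H]3COC(C)(C)O3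
F5 | step 5 | 11-benzyloxy-6α,8α-bis(triethylsilyloxy)driman-7-one | c3ccccc3COC[C@H]1[C@](C)(O[Si](CC)(CC)CC)C(=O)[C@H](O[Si](CC)(CC)CC)[C@H]2C(C)(C)CCC[C@@]21C
F6 | step 5 | 11-benzyloxy-6α,8α-bis(triethylsilyloxy)driman-7β-ol | c3ccccc3COC[C@H]1[C@](C)(O[Si](CC)(CC)CC)[C@@H](O)[C@H](O[Si](CC)(CC)CC)[C@H]2C(C)(C)CCC[C@@]21C
F7 | step 9 | 6α,7β,8α-tris(triethylsilyloxy)-13,14,15,16-tetranorlabd-11-yne | C#C[C@H]1[C@](C)(O[Si](CC)(CC)CC)[C@@H](O[Si](CC)(CC)CC)[C@H](O[Si](CC)(CC)CC)[C@H]2C(C)(C)CCC[C@@]21C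
F8 | step 9 | chlorobis(cyclopentadienyl)[(11E)-6α,7β,8α-tris(triethylsilyloxy)-13,14,15,16-tetranorlabd-11-en-12-yl]zirconium | Cl[Zr](/C=C/[C@H]1[C@](C)(O[Si](CC)(CC)CC)[C@@H](O[Si](CC)(CC)CC)[C@H](O[Si](CC)(CC)CC)[C@H]2C(C)(C)CCC[C@@]21C)(C3C=CC=C3)C3C=CC=C3
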